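**Plan**
- Cuts, in retrosynthetic order: the N–CHO bond and the N–CH2 bond at the homoallylic end of ring C; in ring B the bond between the ketone carbon and the alkylidene carbon; around ring A the propyl C–N bond, the C2–allyl bond, the C3–CH2 bond of the two-carbon arm and the C2–C(sp) bond.
- Forward: ring A (cyclohexane) comes from 3-methylcyclohex-2-en-1-one. Sonogashira coupling, conjugate addition and allylation build C3 and the quaternary C2. Ring B (cyclopentanone) closes in the key step and ring C (azonane) closes last by N-alkylation.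
- Enabling feature: ring B is an α-alkylidene cyclopentanone whose vinylic H is cis to the C=O and whose chain carbon is cis to quaternary C2. This is the syn adduct of an aldehyde C–H across an alkyne held on C2, so a 5-alkynal is the precursor.
- Stereochemistry: C5 from a catalytic asymmetric epoxidation; C3 by conjugate addition cis to the C5 oxygen; C2 by allylation trans to the C3 arm; C1 by reagent-controlled CBS reduction; the E alkene by syn hydroacylation.

Key step: step 16

Remark: ring A locants (C1 = oxygenated carbon next to the quaternary carbon C2, C3 = carbon bearing the two-carbon arm, C5 = methyl carbinol) are kept for every intermediate, also where systematic numbering would differ; PMB = 4-methoxybenzyl, Ns = 2-nitrophenylsulfonyl.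
Remark: the quinine-derived primary amine salt is assumed to be the pseudoenantiomer that gives the (2S,3S)-epoxide 2.

Step 1
Reactants: 1 3-methylcyclohex-2-en-1-one
Product: 2 (2S,3S)-2,3-epoxy-3-methylcyclohexan-1-one
Conditions: 9-amino-9-deoxy-epi-quinine (10 mol %), CF3CO2H (20 mol %), 50% aq. H2O2, dioxane, 30 °C
Reagents that add atoms: hydrogen peroxide, OO
Why: Iminium-activated nucleophilic epoxidation (Weitz–Scheffer type) with a cinchona primary amine salt is established for 3-substituted cyclohexenones, and the catalyst selects the enone face for hydroperoxide attack, which sets the methyl-bearing carbon S (the cis epoxide fixes the neighbouring carbon).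

Step 2
Reactants: 2 (2S,3S)-2,3-epoxy-3-methylcyclohexan-1-one
Product: 3 (S)-3-hydroxy-3-methylcyclohexan-1-one
Conditions: SmI2 (2.2 equiv), THF/MeOH, −90 °C
Reagents that add atoms: none
Why: Single-electron reductive opening of an α,β-epoxy ketone cleaves only the Cα–O bond through the ketyl, so the tertiary C–O bond and its configuration are kept.

Step 3
Reactants: 3 (S)-3-hydroxy-3-methylcyclohexan-1-one
Product: 4 (S)-3-methyl-3-(triethylsilyloxy)cyclohexan-1-one
Conditions: Et3SiOTf, 2,6-lutidine, CH2Cl2, −78 °C → 0 °C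
Reagents that add atoms: triethylsilyl trifluoromethanesulfonate, CC[Si](CC)(CC)OS(=O)(=O)C(F)(F)F
Why: Silyl triflate silylation of a tertiary alcohol is fast at low temperature and turns the β-oxygen into a poor leaving group for the enone chemistry that follows.

Step 4
Reactants: 4 (S)-3-methyl-3-(triethylsilyloxy)cyclohexan-1-one
Product: 6 (S)-5-methyl-5-(triethylsilyloxy)cyclohex-2-en-1-one, via kinetic trimethylsilyl enol ether 5 (not isolated)
Conditions: LiN(iPr)2, Me3SiCl, THF, −78 °C; then Pd(OAc)2 (1.0 equiv), MeCN, rt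
Reagents that add atoms: none
Why: Kinetic enolisation takes the unhindered methylene remote from the quaternary carbon, and the Saegusa–Ito oxidation can place the double bond only on that side because the other β-carbon carries no hydrogen.

Step 5
Reactants: 6 (S)-5-methyl-5-(triethylsilyloxy)cyclohex-2-en-1-one
Product: 7 (S)-2-iodo-5-methyl-5-(triethylsilyloxy)cyclohex-2-en-1-one
Conditions: I2, pyridine, CH2Cl2, 0 °C → rt
Reagents that add atoms: iodine, II
Why: Pyridine-mediated α-iodination of an enone (conjugate addition of pyridine, iodination of the enolate, elimination) is general for β-unsubstituted cyclohexenones and leaves C5 untouched.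

Step 6
Reactants: 8 but-3-yn-1-ol
Product: 9 1-[(but-3-yn-1-yloxy)methyl]-4-methoxybenzene
Conditions: NaH, THF, 0 °C; 4-methoxybenzyl chloride, Bu4NI (cat.), rt
Reagents that add atoms: 4-methoxybenzyl chloride, COc1ccc(CCl)cc1
Why: Williamson etherification is selective because the hydroxyl is far more acidic than the alkyne C–H, and the PMB ether survives fluoride, base and mild acid until it is removed oxidatively.

Step 7
Reactants: 7 (S)-2-iodo-5-methyl-5-(triethylsilyloxy)cyclohex-2-en-1-one; 9 1-[(but-3-yn-1-yloxy)methyl]-4-methoxybenzene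
Product: 10 (S)-2-[4-(PMB-oxy)but-1-yn-1-yl]-5-methyl-5-(triethylsilyloxy)cyclohex-2-en-1-one
Conditions: Pd(PPh3)2Cl2 (5 mol %), CuI (10 mol %), iPr2NH, THF, 0 °C → rt
Reagents that add atoms: none
Why: Sonogashira coupling of 2-iodocycloalkenones with terminal alkynes runs at or below room temperature with only an amine base, so the β-silyloxy ketone is not driven to eliminate.

Step 8
Reactants: 10 (S)-2-[4-(PMB-oxy)but-1-yn-1-yl]-5-methyl-5-(triethylsilyloxy)cyclohex-2-en-1-one; 11 (1,3-dioxolan-2-ylmethyl)magnesium bromide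
Product: 12 (3S,5S)-3-(1,3-dioxolan-2-ylmethyl)-2-[4-(PMB-oxy)but-1-yn-1-yl]-5-methyl-5-(triethylsilyloxy)-1-(trimethylsilyloxy)cyclohex-1-ene
Conditions: CuBr·SMe2 (20 mol %), Me3SiCl, HMPA, THF, −78 °C; Et3N quench
Reagents that add atoms: chlorotrimethylsilane, C[Si](C)(C)Cl
Why: Copper-catalysed, chlorosilane-accelerated conjugate addition of the Grignard reagent attacks C3 axially on the half-chair with the silyloxy group axial and the methyl equatorial, because the incoming carbon then meets oxygen and not methyl in the 1,3-diaxial position, which should place the masked acetaldehyde arm cis to the C5 oxygen (3S).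

Step 9
Reactants: 12 (3S,5S)-3-(1,3-dioxolan-2-ylmethyl)-2-[4-(PMB-oxy)but-1-yn-1-yl]-5-methyl-5-(triethylsilyloxy)-1-(trimethylsilyloxy)cyclohex-1-ene; 13 allyl bromide
Product: 15 (2S,3S,5S)-2-allyl-3-(1,3-dioxolan-2-ylmethyl)-2-[4-(PMB-oxy)but-1-yn-1-yl]-5-methyl-5-(triethylsilyloxy)cyclohexan-1-one, via lithium enolate 14 (not isolated)
Conditions: MeLi, THF, 0 °C; then 13, HMPA, −78 °C → 0 °C
Reagents that add atoms: none
Why: Regiospecific enolate generation from the silyl enol ether and C-alkylation with the reactive allyl halide (enolate alkylation) brings the allyl group in anti to the C3 arm, so quaternary C2 should form with allyl trans and alkynyl cis to that arm (2S).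

Step 10
Reactants: 15 (2S,3S,5S)-2-allyl-3-(1,3-dioxolan-2-ylmethyl)-2-[4-(PMB-oxy)but-1-yn-1-yl]-5-methyl-5-(triethylsilyloxy)cyclohexan-1-one
Product: 16 (1S,2S,3S,5S)-2-allyl-3-(1,3-dioxolan-2-ylmethyl)-2-[4-(PMB-oxy)but-1-yn-1-yl]-5-methyl-5-(triethylsilyloxy)cyclohexan-1-ol
Conditions: (R)-2-methyl-CBS-oxazaborolidine (0.5 equiv), catecholborane, toluene, −78 °C → −20 °C
Reagents that add atoms: none
Why: The Corey–Bakshi–Shibata reduction is reagent controlled, the (R)-oxazaborolidine binding the carbonyl anti to the quaternary C2 and delivering hydride from catecholborane (inert to the allyl group at this temperature) to the face that gives the 1S alcohol, cis to the C5 oxygen and equatorial.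

Step 11
Reactants: 16 (1S,2S,3S,5S)-2-allyl-3-(1,3-dioxolan-2-ylmethyl)-2-[4-(PMB-oxy)but-1-yn-1-yl]-5-methyl-5-(triethylsilyloxy)cyclohexan-1-ol
Product: 17 (1S,2S,3S,5S)-2-allyl-3-(1,3-dioxolan-2-ylmethyl)-2-[4-(PMB-oxy)but-1-yn-1-yl]-5-methylcyclohexane-1,5-diol
Conditions: Bu4NF, THF, rt → 40 °C
Reagents that add atoms: none
Why: Fluoride desilylation removes the only silyl group and needs no acid, which matters because acid could tie the two cis hydroxyls to the neighbouring masked aldehyde as an internal acetal.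

Step 12
Reactants: 17 (1S,2S,3S,5S)-2-allyl-3-(1,3-dioxolan-2-ylmethyl)-2-[4-(PMB-oxy)but-1-yn-1-yl]-5-methylcyclohexane-1,5-diol
Product: 18 (1S,2S,3S,5S)-2-allyl-3-(1,3-dioxolan-2-ylmethyl)-2-[4-(PMB-oxy)but-1-yn-1-yl]-5-methylcyclohexane-1,5-diyl diacetate
Conditions: Ac2O, Et3N, DMAP, CH2Cl2, rt → 40 °C
Reagents that add atoms: acetic anhydride, CC(=O)OC(C)=O
Why: DMAP-catalysed acylation acetylates both the hindered secondary and the equatorial tertiary hydroxyl, and it is placed before nitrogen is introduced so that no sulfonamide N–H competes.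

Step 13
Reactants: 18 (1S,2S,3S,5S)-2-allyl-3-(1,3-dioxolan-2-ylmethyl)-2-[4-(PMB-oxy)but-1-yn-1-yl]-5-methylcyclohexane-1,5-diyl diacetate
Product: 20 (1S,2S,3S,5S)-3-(1,3-dioxolan-2-ylmethyl)-2-(3-hydroxypropyl)-2-[4-(PMB-oxy)but-1-yn-1-yl]-5-methylcyclohexane-1,5-diyl diacetate, via B-alkyl-9-borabicyclononane 19 (not isolated)
Conditions: 9-BBN, THF, 0 °C → rt; then 30% H2O2, aq. NaOAc, 0 °C → rt
Reagents that add atoms: hydrogen peroxide, OO
Why: Hydroboration–oxidation with 9-BBN takes the monosubstituted alkene anti-Markovnikov much faster than the neopentyl internal alkyne and does not reduce esters, and the buffered peroxide oxidation spares the acetates.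

Step 14
Reactants: 20 (1S,2S,3S,5S)-3-(1,3-dioxolan-2-ylmethyl)-2-(3-hydroxypropyl)-2-[4-(PMB-oxy)but-1-yn-1-yl]-5-methylcyclohexane-1,5-diyl diacetate; 21 2-nitrobenzenesulfonamide
Product: 22 (1S,2S,3S,5S)-3-(1,3-dioxolan-2-ylmethyl)-2-[3-(Ns-amino)propyl]-2-[4-(PMB-oxy)but-1-yn-1-yl]-5-methylcyclohexane-1,5-diyl diacetate
Conditions: 21 (3 equiv), PPh3, DIAD, THF, 0 °C → rt
Reagents that add atoms: none
Why: Mitsunobu N-alkylation of the acidic primary sulfonamide, used in excess to suppress double alkylation, converts the primary alcohol into the mono-alkyl sulfonamide under neutral conditions that leave acetates and acetal alone.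

Step 15
Reactants: 22 (1S,2S,3S,5S)-3-(1,3-dioxolan-2-ylmethyl)-2-[3-(Ns-amino)propyl]-2-[4-(PMB-oxy)but-1-yn-1-yl]-5-methylcyclohexane-1,5-diyl diacetate
Product: 23 (1S,2S,3S,5S)-2-[3-(Ns-amino)propyl]-2-[4-(PMB-oxy)but-1-yn-1-yl]-5-methyl-3-(2-oxoethyl)cyclohexane-1,5-diyl diacetate
Conditions: TsOH·H2O (cat.), acetone/H2O, 40 °C
Reagents that add atoms: water, O
Why: Acid-catalysed acetal hydrolysis frees the aldehyde only now, when both ring oxygens are acetylated and cannot form internal acetals, and catalytic sulfonic acid is tolerated by the acetates, the PMB ether and the sulfonamide.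

Step 16
Reactants: 23 (1S,2S,3S,5S)-2-[3-(Ns-amino)propyl]-2-[4-(PMB-oxy)but-1-yn-1-yl]-5-methyl-3-(2-oxoethyl)cyclohexane-1,5-diyl diacetate
Product: 24 cis-fused ring A/ring B (E)-enone diacetate, (1S,2S,3S,5S): ring B = C3–CH2–C(=O)–C(=CH–CH2CH2O-PMB)–C2 with the vinylic H cis to C=O; C2 also bears (CH2)3NHNs
Conditions: [Rh(dppe)]ClO4 (10 mol %, from [Rh(nbd)(dppe)]ClO4 and H2), CH2Cl2, rt
Reagents that add atoms: none
Why: Oxidative addition of the aldehyde C–H to the cationic monovalent rhodium centre gives an acyl rhodium hydride (trivalent rhodium), the tethered alkyne inserts syn into the Rh–H bond, and C–C reductive elimination from the six-membered acyl alkenyl rhodacycle joins the ketone carbon to the alkyne carbon on C2. The closest known reaction type is the cationic rhodium/diphosphine-catalysed intramolecular hydroacylation of 5-alkynals to (E)-α-alkylidenecyclopentanones. Ring B closes in the 5-exo-dig mode. No new stereocentre arises; the alkene geometry follows from syn delivery of acyl and hydrogen, which puts H cis to the carbonyl and the chain cis to C2, and the cis ring fusion is inherited from the cis arrangement of arm and alkyne in 23. The step needs exo acyl delivery to beat 6-endo closure and decarbonylation. This is secured by the five-atom spacing of aldehyde and alkyne, the chelating diphosphine, and the quaternary propargylic carbon, which has no hydrogen to isomerise and presses the two reacting groups together (Thorpe–Ingold effect).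

Step 17
Reactants: 24 cis-fused ring A/ring B (E)-enone diacetate with PMB ether and NsNH chain
Product: 25 cis-fused ring A/ring B (E)-enone diacetate, (1S,2S,3S,5S): alkylidene = 3-hydroxypropylidene; C2 bears (CH2)3NHNs
Conditions: DDQ, CH2Cl2/pH 7 buffer, 0 °C → rt
Reagents that add atoms: none
Why: Oxidative PMB ether cleavage (hydride abstraction to the benzylic oxocarbenium ion, then hydrolysis) is neutral and leaves the electron-poor enone, the acetates and the sulfonamide intact.

Step 18
Reactants: 25 cis-fused ring A/ring B (E)-enone diacetate with 3-hydroxypropylidene and NsNH chain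
Product: 26 N-Ns tricycle, (1S,2S,3S,5S,E): azonane ring C = C(alkylidene)=CH–CH2–CH2–N(Ns)–CH2–CH2–CH2–C2
Conditions: PPh3, DIAD, toluene (0.005 M), rt
Reagents that add atoms: none
Why: Intramolecular Fukuyama–Mitsunobu alkylation of the sulfonamide by the primary alcohol at high dilution should close the nine-membered ring, helped by the cis placement of the hydroxyethyl chain and C2 across the exocyclic alkene.

Step 19
Reactants: 26 N-Ns tricycle
Product: 27 secondary amine tricycle, (1S,2S,3S,5S,E): as 26 with N–H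
Conditions: PhSH, K2CO3, MeCN, rt
Reagents that add atoms: none
Why: Thiolate adds to the nitroarene and expels SO2 and the amine (nucleophilic aromatic substitution through a Meisenheimer complex) under mild base that spares the acetates, while any thiol added to the enone should revert because thia-Michael addition is reversible and the thiolate is consumed.

Step 20
Reactants: 27 secondary amine tricycle
Product: 28 target, (1S,2S,3S,5S,E)-N-formyl azonane-fused enone diacetate
Conditions: acetic formic anhydride, CH2Cl2, 0 °C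
Reagents that add atoms: acetic formic anhydride, CC(=O)OC=O
Why: N-formylation by the mixed anhydride transfers the formyl group much faster than acetyl and caps the amine before it can engage the ring B ketone across the ring.

**Compound list**
1 | 3-methylcyclohex-2-en-1-one | CC1=CC(=O)CCC1 | starting material
2 | (2S,3S)-2,3-epoxy-3-methylcyclohexan-1-one | O=C1CCC[C@]2(C)O[C@H]12 | intermediate
3 | (S)-3-hydroxy-3-methylcyclohexan-1-one | O=C1C[C@@](C)(O)CCC1 | intermediate
4 | (S)-3-methyl-3-(triethylsilyloxy)cyclohexan-1-one | O=C1C[C@@](C)(O[Si](CC)(CC)CC)CCC1 | intermediate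
5 | kinetic trimethylsilyl enol ether of 4, (S)-1-methyl-1-(triethylsilyloxy)-3-(trimethylsilyloxy)cyclohex-3-ene | C[Si](C)(C)OC1=CCC[C@](C)(O[Si](CC)(CC)CC)C1 | intermediate
6 | (S)-5-methyl-5-(triethylsilyloxy)cyclohex-2-en-1-one | O=C1C=CC[C@](C)(O[Si](CC)(CC)CC)C1 | intermediate
7 | (S)-2-iodo-5-methyl-5-(triethylsilyloxy)cyclohex-2-en-1-one | O=C1C(I)=CC[C@](C)(O[Si](CC)(CC)CC)C1 | intermediate
8 | but-3-yn-1-ol | C#CCCO | starting material
9 | 1-[(but-3-yn-1-yloxy)methyl]-4-methoxybenzene | C#CCCOCc1ccc(OC)cc1 | intermediate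
10 | (S)-2-[4-(PMB-oxy)but-1-yn-1-yl]-5-methyl-5-(triethylsilyloxy)cyclohex-2-en-1-one | O=C1C(C#CCCOCc2ccc(OC)cc2)=CC[C@](C)(O[Si](CC)(CC)CC)C1 | intermediate
11 | (1,3-dioxolan-2-ylmethyl)magnesium bromide | Br[Mg]CC1OCCO1 | starting material
12 | (3S,5S)-3-(1,3-dioxolan-2-ylmethyl)-2-[4-(PMB-oxy)but-1-yn-1-yl]-5-methyl-5-(triethylsilyloxy)-1-(trimethylsilyloxy)cyclohex-1-ene | C[Si](C)(C)OC1=C(C#CCCOCc2ccc(OC)cc2)[C@H](CC2OCCO2)C[C@](C)(O[Si](CC)(CC)CC)C1 | intermediate
13 | allyl bromide | C=CCBr | starting material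
14 | lithium enolate corresponding to 12 | [Li]OC1=C(C#CCCOCc2ccc(OC)cc2)[C@H](CC2OCCO2)C[C@](C)(O[Si](CC)(CC)CC)C1 | intermediate
15 | (2S,3S,5S)-2-allyl-3-(1,3-dioxolan-2-ylmethyl)-2-[4-(PMB-oxy)but-1-yn-1-yl]-5-methyl-5-(triethylsilyloxy)cyclohexan-1-one | O=C1C[C@@](C)(O[Si](CC)(CC)CC)C[C@@H](CC2OCCO2)[C@]1(C#CCCOCc1ccc(OC)cc1)CC=C | intermediate
16 | (1S,2S,3S,5S)-2-allyl-3-(1,3-dioxolan-2-ylmethyl)-2-[4-(PMB-oxy)but-1-yn-1-yl]-5-methyl-5-(triethylsilyloxy)cyclohexan-1-ol | O[C@H]1C[C@@](C)(O[Si](CC)(CC)CC)C[C@@H](CC2OCCO2)[C@]1(C#CCCOCc1ccc(OC)cc1)CC=C | intermediate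
17 | (1S,2S,3S,5S)-2-allyl-3-(1,3-dioxolan-2-ylmethyl)-2-[4-(PMB-oxy)but-1-yn-1-yl]-5-methylcyclohexane-1,5-diol | O[C@H]1C[C@@](C)(O)C[C@@H](CC2OCCO2)[C@]1(C#CCCOCc1ccc(OC)cc1)CC=C | intermediate
18 | (1S,2S,3S,5S)-2-allyl-3-(1,3-dioxolan-2-ylmethyl)-2-[4-(PMB-oxy)but-1-yn-1-yl]-5-methylcyclohexane-1,5-diyl diacetate | CC(=O)O[C@H]1C[C@@](C)(OC(C)=O)C[C@@H](CC2OCCO2)[C@]1(C#CCCOCc1ccc(OC)cc1)CC=C | intermediate
19 | B-alkyl-9-borabicyclononane adduct of 18 (boron on the terminal carbon of the former allyl group) | CC(=O)O[C@H]1C[C@@](C)(OC(C)=O)C[C@@H](CC2OCCO2)[C@]1(C#CCCOCc1ccc(OC)cc1)CCCB1C2CCCC1CCC2 | intermediate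
20 | (1S,2S,3S,5S)-3-(1,3-dioxolan-2-ylmethyl)-2-(3-hydroxypropyl)-2-[4-(PMB-oxy)but-1-yn-1-yl]-5-methylcyclohexane-1,5-diyl diacetate | CC(=O)O[C@H]1C[C@@](C)(OC(C)=O)C[C@@H](CC2OCCO2)[C@]1(C#CCCOCc1ccc(OC)cc1)CCCO | intermediate
21 | 2-nitrobenzenesulfonamide | NS(=O)(=O)c1ccccc1[N+](=O)[O-] | starting material
22 | (1S,2S,3S,5S)-3-(1,3-dioxolan-2-ylmethyl)-2-[3-(Ns-amino)propyl]-2-[4-(PMB-oxy)but-1-yn-1-yl]-5-methylcyclohexane-1,5-diyl diacetate | CC(=O)O[C@H]1C[C@@](C)(OC(C)=O)C[C@@H](CC2OCCO2)[C@]1(C#CCCOCc1ccc(OC)cc1)CCCNS(=O)(=O)c1ccccc1[N+](=O)[O-] | intermediate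
23 | (1S,2S,3S,5S)-2-[3-(Ns-amino)propyl]-2-[4-(PMB-oxy)but-1-yn-1-yl]-5-methyl-3-(2-oxoethyl)cyclohexane-1,5-diyl diacetate (the 5-alkynal) | CC(=O)O[C@H]1C[C@@](C)(OC(C)=O)C[C@@H](CC=O)[C@]1(C#CCCOCc1ccc(OC)cc1)CCCNS(=O)(=O)c1ccccc1[N+](=O)[O-] | intermediate
24 | cis-fused ring A/ring B (E)-enone diacetate, (1S,2S,3S,5S), alkylidene = 3-(PMB-oxy)propylidene, C2 bears (CH2)3NHNs | CC(=O)O[C@H]1C[C@@](C)(OC(C)=O)C[C@H]2CC(=O)/C(=C/CCOCc3ccc(OC)cc3)[C@]21CCCNS(=O)(=O)c1ccccc1[N+](=O)[O-] | intermediate
25 | cis-fused ring A/ring B (E)-enone diacetate, (1S,2S,3S,5S), alkylidene = 3-hydroxypropylidene, C2 bears (CH2)3NHNs | CC(=O)O[C@H]1C[C@@](C)(OC(C)=O)C[C@H]2CC(=O)/C(=C/CCO)[C@]21CCCNS(=O)(=O)c1ccccc1[N+](=O)[O-] | intermediate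
26 | N-Ns tricycle, (1S,2S,3S,5S,E), azonane ring C closed | CC(=O)O[C@H]1C[C@@](C)(OC(C)=O)C[C@H]2CC(=O)/C3=C/CCN(S(=O)(=O)c4ccccc4[N+](=O)[O-])CCC[C@@]321 | intermediate
27 | secondary amine tricycle, (1S,2S,3S,5S,E) | CC(=O)O[C@H]1C[C@@](C)(OC(C)=O)C[C@H]2CC(=O)/C3=C/CCNCCC[C@@]321 | intermediate
28 | CNP0137427.1, (1S,2S,3S,5S,E)-N-formyl azonane-fused enone diacetate | CC(=O)O[C@H]1C[C@@](C)(OC(C)=O)C[C@H]2CC(=O)/C3=C/CCN(C=O)CCC[C@@]321 | target

Total step count: 20
Longest linear sequence: 19 steps (1 to 28 through steps 1–5 and 7–20; step 6 prepares the alkyne separately)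

**Steps most likely to fail**

Step 8. The risk is poor facial selectivity of the carbon nucleophile at C3, with attack anti to the silyloxy group competing with the desired attack anti to the methyl group. The fallback delivers hydrogen instead of carbon to C3 under catalyst control. It sets out from 12 of whatever C3 composition. Saegusa–Ito oxidation (Pd(OAc)2, MeCN) erases C3 and should give the tetrasubstituted enone (S)-3-(1,3-dioxolan-2-ylmethyl)-2-[4-(PMB-oxy)but-1-yn-1-yl]-5-methyl-5-(triethylsilyloxy)cyclohex-2-en-1-one F1. Asymmetric copper hydride conjugate reduction (Cu(OAc)2, the DTBM-SEGPHOS antipode that places hydrogen trans to the C5 oxygen, polymethylhydrosiloxane, toluene; fluoride work-up) should then give the C2-epimeric ketone (3S,5S)-3-(1,3-dioxolan-2-ylmethyl)-2-[4-(PMB-oxy)but-1-yn-1-yl]-5-methyl-5-(triethylsilyloxy)cyclohexan-1-one F2. Thermodynamic enolisation at the doubly activated C2–H (NaH, THF, 0 °C) and allylation with 13, anti to the C3 arm, brings the sequence back to 15.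

Step 10. The risk is hydride delivery to the wrong carbonyl face, because the axial C5 methyl group hinders the face the catalyst must use (a mismatched case) or the hindered ketone reacts only through the uncatalysed background path. The fallback replaces kinetic hydride delivery by thermodynamic control. It sets out from 15 and uses an equilibrating Meerwein–Ponndorf–Verley reduction (Al(OiPr)3, iPrOH, reflux, trace of acetone). The 1S alcohol is the only epimer with an equatorial hydroxyl free of a 1,3-diaxial contact with the C5 methyl, so equilibration should favour it. The fallback returns directly to 16 and makes no new compound (F0).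

Step 16. The risk is loss of catalyst activity through binding of the sulfonamide or nitro group to the cationic metal, or decarbonylation of the acyl rhodium hydride before the alkyne inserts. The fallback forms the same C–C bond by reductive coupling instead of C–H activation. It sets out from 23 and uses a rhodium-catalysed, hydrogen-mediated aldehyde–alkyne cyclisation ([Rh(cod)2]OTf, BINAP, a carboxylic acid co-catalyst, H2 at 1 atm, ClCH2CH2Cl). An oxarhodacyclopentene forms and is cleaved by hydrogen, which should give the cis-fused allylic alcohol F3 with the vinylic hydrogen cis to the new C–C bond; the carbinol configuration is irrelevant. Oxidation with Dess–Martin periodinane (CH2Cl2, rt) then returns to 24.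

Further compounds
F1 | step 8 | (S)-3-(1,3-dioxolan-2-ylmethyl)-2-[4-(PMB-oxy)but-1-yn-1-yl]-5-methyl-5-(triethylsilyloxy)cyclohex-2-en-1-one | O=C1C(C#CCCOCc2ccc(OC)cc2)=C(CC2OCCO2)C[C@](C)(O[Si](CC)(CC)CC)C1
F2 | step 8 | (3S,5S)-3-(1,3-dioxolan-2-ylmethyl)-2-[4-(PMB-oxy)but-1-yn-1-yl]-5-methyl-5-(triethylsilyloxy)cyclohexan-1-one, C2 epimers | O=C1C(C#CCCOCc2ccc(OC)cc2)[C@H](CC2OCCO2)C[C@](C)(O[Si](CC)(CC)CC)C1
F0 | step 10 | none | none
F3 | step 16 | cis-fused ring A/ring B (E)-allylic alcohol diacetate, (1S,2S,3R,5S), ring B carbinol in place of the ketone of 24, carbinol configuration open | CC(=O)O[C@H]1C[C@@](C)(OC(C)=O)C[C@H]2CC(O)/C(=C/CCOCc3ccc(OC)cc3)[C@]21CCCNS(=O)(=O)c1ccccc1[N+](=O)[O-]
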